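**Strategy.** The route rests on disconnecting the bond between C1 of one syringyl ring and its benzylic CH2. In the target this CH2 sits in an Ar–CH2–CH–CH2OH array, a masked β-aryl carbonyl pattern. Raising that CH2OH carbon to a lactone carbonyl gives the precursor, (R)-β-(4-benzyloxy-3,5-dimethoxybenzyl)-α-methylene-γ-butyrolactone, whose exocyclic CH2 is the future benzylic carbon. A rhodium-catalysed conjugate addition of a syringyl boronate forges the aryl–CH2 bond. Protonation and in-flask equilibration, controlled by the existing β-stereocentre, set the second stereocentre trans, so the complete dibenzylbutyrolactone skeleton arises in one operation. Lactone reduction and debenzylation then give the target.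

Key step: step 7

Assumption: the (S,S)-Et-DuPhos–Rh catalyst of step 3 is taken, by analogy with itaconate half-esters, to deliver the (R)-succinate; if the sense proves opposite, the (R,R)-ligand is used instead.

Step 1
Reactants: 1 syringaldehyde (4-hydroxy-3,5-dimethoxybenzaldehyde)
Product: 2 4-(benzyloxy)-3,5-dimethoxybenzaldehyde
Conditions: BnBr, K2CO3, DMF, 60 °C
Reagents that add atoms: benzyl bromide BrCc1ccccc1
Why: Williamson etherification of the acidic phenoxide with a reactive benzylic halide; the benzyl ether should survive the base, hydride and Rh steps and is removed by hydrogenolysis at the end.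

Step 2
Reactants: 2 4-(benzyloxy)-3,5-dimethoxybenzaldehyde; 3 dimethyl succinate
Product: 5 (E)-4-[4-(benzyloxy)-3,5-dimethoxyphenyl]-3-(methoxycarbonyl)but-3-enoic acid, via paraconate lactone 4 (not isolated)
Conditions: NaOMe, MeOH, reflux; then aq. HCl
Reagents that add atoms: none
Why: Stobbe condensation, in which aldol addition of the succinate enolate, lactonisation to the paraconic ester and irreversible E1cB ring opening should give the half-ester with the aryl group trans to CO2Me.

Step 3
Reactants: 5 (E)-4-[4-(benzyloxy)-3,5-dimethoxyphenyl]-3-(methoxycarbonyl)but-3-enoic acid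
Product: 6 (R)-4-[4-(benzyloxy)-3,5-dimethoxyphenyl]-3-(methoxycarbonyl)butanoic acid
Conditions: [Rh(cod)((S,S)-Et-DuPhos)]OTf (1 mol%), NaOMe (10 mol%), H2 (5 bar), MeOH, rt
Reagents that add atoms: none
Why: Rh-catalysed asymmetric hydrogenation of an itaconate-type half-ester, in which chelation of the alkene and the β-carboxylate to the chiral bisphosphine–Rh centre fixes the face of H2 delivery and sets the (R) stereocentre; benzyl ethers are inert to the homogeneous catalyst.

Step 4
Reactants: 6 (R)-4-[4-(benzyloxy)-3,5-dimethoxyphenyl]-3-(methoxycarbonyl)butanoic acid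
Product: 8 (R)-4-[4-(benzyloxy)-3,5-dimethoxybenzyl]dihydrofuran-2(3H)-one, via hydroxy acid 7 (not isolated)
Conditions: KOH (1 equiv), EtOH, 0 °C; CaCl2, NaBH4, EtOH, −10 °C to rt; then 2 M HCl
Reagents that add atoms: none
Why: Chemoselective borohydride reduction, since the carboxylate salt is inert to Ca(BH4)2 while the methyl ester is reduced, followed by acid-promoted lactonisation of the γ-hydroxy acid; one equivalent of base at low temperature should leave the stereocentre α to the ester untouched.

Step 5
Reactants: 8 (R)-4-[4-(benzyloxy)-3,5-dimethoxybenzyl]dihydrofuran-2(3H)-one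
Product: 10 (R)-4-[4-(benzyloxy)-3,5-dimethoxybenzyl]-3-methylenedihydrofuran-2(3H)-one, via sodium 3-formyl-lactone enolate 9 (not isolated)
Conditions: NaH, HCO2Et, THF, 0 °C to rt; then (CH2O)n, THF, 65 °C
Reagents that add atoms: formaldehyde (as paraformaldehyde) C=O
Why: α-Methylenation of a lactone through its α-formyl derivative, in which Claisen formylation at C3, aldol addition to formaldehyde, formyl transfer and β-elimination of formate should give the exocyclic alkene; C4 is not involved and keeps its configuration.

Step 6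
Reactants: 11 4-hydroxy-3,5-dimethoxyphenylboronic acid pinacol ester
Product: 12 2-[4-(benzyloxy)-3,5-dimethoxyphenyl]-4,4,5,5-tetramethyl-1,3,2-dioxaborolane
Conditions: BnBr, K2CO3, acetone, reflux
Reagents that add atoms: benzyl bromide BrCc1ccccc1
Why: Williamson etherification; the pinacol boronate tolerates anhydrous carbonate, and protection suppresses protodeboronation of the otherwise very electron-rich phenoxide in the next step.

Step 7
Reactants: 10 (R)-4-[4-(benzyloxy)-3,5-dimethoxybenzyl]-3-methylenedihydrofuran-2(3H)-one; 12 2-[4-(benzyloxy)-3,5-dimethoxyphenyl]-4,4,5,5-tetramethyl-1,3,2-dioxaborolane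
Product: 14 (3R,4R)-3,4-bis[4-(benzyloxy)-3,5-dimethoxybenzyl]dihydrofuran-2(3H)-one (trans), via cis-lactone 13 (not isolated)
Conditions: [Rh(cod)OH]2 (3 mol%), K3PO4 (0.5 equiv), dioxane/H2O (10:1), 60 °C; then DBU (0.5 equiv), 60 °C; aq. HCl work-up
Reagents that add atoms: none
Why: Transmetalation of 12 to the Rh(I) hydroxide gives an aryl–rhodium species that adds across the exocyclic C=C of 10 with the aryl group going to the unsubstituted CH2 terminus, forming the bond between syringyl C1 and the benzylic carbon and a rhodium oxa-π-allyl (enolate) that water protonates at C3 to regenerate Rh–OH. The closest known reaction type is the Hayashi–Miyaura rhodium-catalysed 1,4-addition of arylboron reagents to 1,1-disubstituted acrylate-type acceptors (itaconates, α-methylene lactones) with α-protonation. No ring is closed. The only new stereocentre, C3, arises in the protonation: kinetic proton delivery anti to the C4 benzyl group should favour the cis epimer 13, and DBU, added only after 10 is consumed, should equilibrate it through the lactone enolate to the more stable trans (3R,4R) lactone 14, so that C4 (set in step 3, not enolisable) controls C3. The step needs regioselective aryl delivery to the CH2 terminus, secured by the polarisation and steric bias of the 1,1-disubstituted enoate, and protonolysis in preference to β-hydride elimination, secured by the aqueous medium and the O-bound enolate. Migration of the exocyclic alkene into the ring, which would erase C4, is avoided by withholding the amidine base until the addition is complete.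

Step 8
Reactants: 14 (3R,4R)-3,4-bis[4-(benzyloxy)-3,5-dimethoxybenzyl]dihydrofuran-2(3H)-one
Product: 15 (2R,3R)-2,3-bis[4-(benzyloxy)-3,5-dimethoxybenzyl]butane-1,4-diol
Conditions: LiAlH4, THF, 0 °C to rt; Fieser work-up
Reagents that add atoms: none
Why: Hydride reduction of the lactone to the 1,4-diol is fast relative to enolisation, so both stereocentres should be carried over unchanged; benzyl and methyl ethers are inert.

Step 9
Reactants: 15 (2R,3R)-2,3-bis[4-(benzyloxy)-3,5-dimethoxybenzyl]butane-1,4-diol
Product: 16 (2R,3R)-2,3-bis(4-hydroxy-3,5-dimethoxybenzyl)butane-1,4-diol (5,5'-dimethoxysecoisolariciresinol)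
Conditions: H2 (1 atm), 10% Pd/C, MeOH/EtOAc, rt
Reagents that add atoms: none
Why: Hydrogenolysis of the two benzyl aryl ethers frees both phenols; the aliphatic C–O bonds, the methyl ethers and the stereocentres are not affected under these neutral conditions.

**Compound list**

1 | syringaldehyde (4-hydroxy-3,5-dimethoxybenzaldehyde) | COc1cc(C=O)cc(OC)c1O | starting material
2 | 4-(benzyloxy)-3,5-dimethoxybenzaldehyde | COc1cc(C=O)cc(OC)c1OCc1ccccc1 | intermediate
3 | dimethyl succinate | COC(=O)CCC(=O)OC | starting material
4 | methyl 2-[4-(benzyloxy)-3,5-dimethoxyphenyl]-5-oxotetrahydrofuran-3-carboxylate (paraconate lactone, mixture of stereoisomers) | COC(=O)C1CC(=O)OC1c1cc(OC)c(OCc2ccccc2)c(OC)c1 | intermediate (not isolated)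
5 | (E)-4-[4-(benzyloxy)-3,5-dimethoxyphenyl]-3-(methoxycarbonyl)but-3-enoic acid | COC(=O)/C(CC(=O)O)=C/c1cc(OC)c(OCc2ccccc2)c(OC)c1 | intermediate
6 | (R)-4-[4-(benzyloxy)-3,5-dimethoxyphenyl]-3-(methoxycarbonyl)butanoic acid | COC(=O)[C@@H](CC(=O)O)Cc1cc(OC)c(OCc2ccccc2)c(OC)c1 | intermediate
7 | (R)-4-[4-(benzyloxy)-3,5-dimethoxyphenyl]-3-(hydroxymethyl)butanoic acid (present as its carboxylate) | OC[C@@H](CC(=O)O)Cc1cc(OC)c(OCc2ccccc2)c(OC)c1 | intermediate (not isolated)
8 | (R)-4-[4-(benzyloxy)-3,5-dimethoxybenzyl]dihydrofuran-2(3H)-one | O=C1C[C@@H](Cc2cc(OC)c(OCc3ccccc3)c(OC)c2)CO1 | intermediate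
9 | sodium enolate of (R)-4-[4-(benzyloxy)-3,5-dimethoxybenzyl]-3-formyldihydrofuran-2(3H)-one | [Na+].[O-]C=C1C(=O)OC[C@@H]1Cc1cc(OC)c(OCc2ccccc2)c(OC)c1 | intermediate (not isolated)
10 | (R)-4-[4-(benzyloxy)-3,5-dimethoxybenzyl]-3-methylenedihydrofuran-2(3H)-one | C=C1[C@@H](Cc2cc(OC)c(OCc3ccccc3)c(OC)c2)COC1=O | intermediate
11 | 4-hydroxy-3,5-dimethoxyphenylboronic acid pinacol ester | COc1cc(B2OC(C)(C)C(C)(C)O2)cc(OC)c1O | starting material
12 | 2-[4-(benzyloxy)-3,5-dimethoxyphenyl]-4,4,5,5-tetramethyl-1,3,2-dioxaborolane | COc1cc(B2OC(C)(C)C(C)(C)O2)cc(OC)c1OCc1ccccc1 | intermediate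
13 | (3S,4R)-3,4-bis[4-(benzyloxy)-3,5-dimethoxybenzyl]dihydrofuran-2(3H)-one (cis) | O=C1OC[C@H](Cc2cc(OC)c(OCc3ccccc3)c(OC)c2)[C@@H]1Cc1cc(OC)c(OCc2ccccc2)c(OC)c1 | intermediate (not isolated)
14 | (3R,4R)-3,4-bis[4-(benzyloxy)-3,5-dimethoxybenzyl]dihydrofuran-2(3H)-one (trans) | O=C1OC[C@H](Cc2cc(OC)c(OCc3ccccc3)c(OC)c2)[C@H]1Cc1cc(OC)c(OCc2ccccc2)c(OC)c1 | intermediate
15 | (2R,3R)-2,3-bis[4-(benzyloxy)-3,5-dimethoxybenzyl]butane-1,4-diol | COc1cc(C[C@@H](CO)[C@H](CO)Cc2cc(OC)c(OCc3ccccc3)c(OC)c2)cc(OC)c1OCc1ccccc1 | intermediate
16 | (2R,3R)-2,3-bis(4-hydroxy-3,5-dimethoxybenzyl)butane-1,4-diol (5,5'-dimethoxysecoisolariciresinol) | COc1cc(C[C@@H](CO)[C@H](CO)Cc2cc(OC)c(O)c(OC)c2)cc(OC)c1O | target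

**Step count.** Total: 9 steps. Longest linear sequence: 8 steps (steps 1–5 and 7–9); step 6 is a one-step side branch.

**Steps most likely to fail**

1. Step 7 (key step). The aryl–rhodium intermediate may undergo β-hydride elimination (Heck-type arylation) instead of protonolysis. The electron-rich boronate may be lost by protodeboronation. The exocyclic double bond may migrate into the ring before addition, which would erase the C4 stereocentre. Fallback, setting out from 10 and returning at 14: a copper-catalysed conjugate addition of an aryl Grignard reagent forms the same aryl–CH2 bond by a different mechanism. Commercial 4-bromo-2,6-dimethoxyphenol would be benzylated (BnBr, K2CO3, DMF) to 2-(benzyloxy)-5-bromo-1,3-dimethoxybenzene F1. Magnesium in THF would convert it into [4-(benzyloxy)-3,5-dimethoxyphenyl]magnesium bromide F2. Addition of F2 to 10 with CuBr·SMe2 (10 mol%) in THF at −40 °C, quenching with aqueous NH4Cl and equilibration of the crude cis/trans mixture with DBU should give 14.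

2. Step 5. Under the basic conditions the new exocyclic alkene may isomerise to the endocyclic butenolide, with loss of the C4 stereocentre, or the methylene lactone may oligomerise. Formyl transfer may also be incomplete. Fallback, setting out from 8 and returning at 10: a Mannich/elimination sequence that keeps the basic step short and cold. Deprotonation of 8 with LDA (THF, −78 °C) and trapping with Eschenmoser's salt should give (3S,4R)-3-[(dimethylamino)methyl]-4-[4-(benzyloxy)-3,5-dimethoxybenzyl]dihydrofuran-2(3H)-one F3. Quaternisation with MeI in MeOH should give the trimethylammonium iodide F4. Treatment with aqueous NaHCO3 in CH2Cl2 at rt should eliminate trimethylamine and give 10.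

3. Step 3. Facial selectivity in hydrogenating the trisubstituted, electron-rich benzylidene succinate may be insufficient, or of the wrong sense. Fallback, setting out from 5 and returning at 6: classical resolution instead of asymmetric catalysis. Hydrogenation of 5 with an achiral catalyst that spares benzyl ethers ([Rh(nbd)(dppb)]BF4, H2, MeOH) should give racemic 4-[4-(benzyloxy)-3,5-dimethoxyphenyl]-3-(methoxycarbonyl)butanoic acid F5. Fractional crystallisation would use 1-phenylethylamine, where the amine enantiomer is chosen to give the less soluble 1-phenylethylammonium salt of the (R)-acid F6. Acidification with cold dilute HCl should liberate 6.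

**Further compounds**

F1 | step 7 | 2-(benzyloxy)-5-bromo-1,3-dimethoxybenzene | COc1cc(Br)cc(OC)c1OCc1ccccc1
F2 | step 7 | [4-(benzyloxy)-3,5-dimethoxyphenyl]magnesium bromide | COc1cc([Mg]Br)cc(OC)c1OCc1ccccc1
F3 | step 5 | (3S,4R)-3-[(dimethylamino)methyl]-4-[4-(benzyloxy)-3,5-dimethoxybenzyl]dihydrofuran-2(3H)-one | O=C1OC[C@H](Cc2cc(OC)c(OCc3ccccc3)c(OC)c2)[C@H]1CN(C)C
F4 | step 5 | {(3S,4R)-4-[4-(benzyloxy)-3,5-dimethoxybenzyl]-2-oxotetrahydrofuran-3-yl}methyl-trimethylammonium iodide | O=C1OC[C@H](Cc2cc(OC)c(OCc3ccccc3)c(OC)c2)[C@H]1C[N+](C)(C)C.[I-]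
F5 | step 3 | racemic 4-[4-(benzyloxy)-3,5-dimethoxyphenyl]-3-(methoxycarbonyl)butanoic acid | COC(=O)C(CC(=O)O)Cc1cc(OC)c(OCc2ccccc2)c(OC)c1
F6 | step 3 | 1-phenylethylammonium (R)-4-[4-(benzyloxy)-3,5-dimethoxyphenyl]-3-(methoxycarbonyl)butanoate (the SMILES omits the configuration of the amine) | COC(=O)[C@@H](CC(=O)[O-])Cc1cc(OC)c(OCc2ccccc2)c(OC)c1.CC([NH3+])c1ccccc1
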